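Read these four set-ups as one contest between two nucleophiles for the intermediate.

    starting material → intermediate (k1 = 0.13 s⁻¹)
    first nucleophile + intermediate → target (k2 = 15 M⁻¹ s⁻¹)
    second nucleophile + intermediate → other capture product (k3 = 170 M⁻¹ s⁻¹)
    intermediate → solvolysis product (k4 = 0.74 s⁻¹)
    target → over-reaction product (k5 = 0.011 s⁻¹)

all flasks: first nucleophile 0.660 M; second nucleophile 0.429 M
- alpha: starting material 0.33 M; one stirred flow tank at steady state, fed with the mixture as stated, mean residence time 40 s
- zeta: starting material 0.33 M; plug flow through a tube for 40 s, no back-mixing; time 40 s
- gamma: starting material 0.33 M (fed, over 32.0 s); all but starting material at the start; starting material goes in evenly over 32.0 s, the run ends at 40 s; time 40 s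
- eta: starting material 0.33 M; everything together in a closed stirred flask, run for 40 s; time 40 s

- the set-up with the highest share of target in all that became target or other capture product or solvolysis product or over-reaction product, at the outlet or at the end ("none" if the first two lie within 2 percentage points) (alpha / zeta / gamma / eta / none)
- share of target in all that became target or other capture product or solvolysis product or over-reaction product, at the outlet or at the end, alpha
- share of target in all that became target or other capture product or solvolysis product or over-reaction product, at the outlet or at the end, zeta
- share of target in all that became target or other capture product or solvolysis product or over-reaction product, at the outlet or at the end, gamma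
- share of target in all that became target or other capture product or solvolysis product or over-reaction product, at the outlet or at the end, eta

- the stated concentrations are those of everything mixed, before any reaction; amounts are the same in each set-up
- the feed brings no volume worth counting
- run time (zeta): 40 s

Both captures draw on the same intermediate, so we set their rates equal. With the first nucleophile as charged this gives 0.0582 M, the second-nucleophile concentration at which both captures run equally fast; we call it the crossover level, and it is that charge divided by the selectivity factor 11.3.

But the starting material can pull the second nucleophile down by its own charge at most, to a floor of 0.0990 M. That floor stands above the crossover level, so in every set-up target is the minor capture throughout. Solvolysis we neglect, at 0.74 s⁻¹ against 16.8 s⁻¹.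

Dividing the two capture rates, with the first nucleophile held as charged, target made (what later over-reacts included) equals the crossover level times the logarithm of charged over remaining second nucleophile. The floor as remainder gives 0.0854 M. Every target formed spares second nucleophile, so we add it back and repeat: 0.0492 M, then 0.0619 M. That brackets target made at 14.9% to 18.8% of the charge.

As an estimate we date target to one lifetime of the starting material, 7.69 s, and over-reaction for the rest of the run then leaves 70.1% of it. In eta, and in zeta, which runs the same clock, we expect 10.4% to 13.1%. For alpha and gamma our reckoning stops here.

The forecast puts alpha at 13.7%, zeta at 12.1%, gamma at 13.6% and eta at 12.1%, best none, with “no clear winner stands out”.

The simulation gives 13.8%, 11.9%, 13.5% and 11.9% in that order, best none.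

Eta ends with 0.160 M of second nucleophile, above the crossover level. The neighbour, eta with 0.11 M of second nucleophile, has a charge below that of the starting material, so no floor holds it above the crossover level, and other capture product is capped at 33.3% of the charge. At 40.0 s that flask reads 0.001755 M of second nucleophile, less than the crossover level, other capture product 32.8%, over-reaction product 17.4% and target 43.8%.

The rate constants belong to no real substance; no experiment stands behind them.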